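**Plan**

1. Retrosynthesis: remove the C5 chlorine and the C7 acetate. Then cut the C7–C8 bond of the carbocycle, the exocyclic C4a=C5 bond, the 4-pyranone ring (C3–C4 and O2–C1), and last the two side-chain alkenes.
2. Enabling feature: C8(=O)–C7(O)(CH3) is an acyloin unit inside the six-membered carbocycle. C7 also carries the C6 ketone, and C8 hangs on the enol-ether carbon C8a of the pyran ring. Opened at C7–C8, this is a 4H-pyran-3-carbaldehyde whose 4-(2,3-dioxobutylidene) arm places an activated methyl ketone in reach of the aldehyde carbon.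
3. Forward order: side-chain dienoic acid, then the 4-pyranone ring, its 4-thione, the exocyclic C=C by sulfide contraction, and release of aldehyde and 1,2-dione. The carbocycle is then closed by a carbene-catalysed benzoin reaction, followed by acetylation and chlorination.
4. Stereochemistry: the side-chain centre comes from (S)-2-methylbutan-1-ol. C7 is set in the ring closure by a chiral triazolium carbene catalyst. Both side-chain alkenes are E from a stabilized Wittig ylide and a Horner–Wadsworth–Emmons reaction.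

Key step: step 10

Remark: core atoms are numbered as in the isochromene target (C1, O2, C3, C4, C4a, C5–C8, C8a); the exocyclic C4a=C5 bond of the push–pull 4-ylidene-4H-pyrans 21–23 is assumed to isomerize freely at room temperature and is written without a descriptor.

**Route**

Step 1
Reactants: 1 (S)-2-methylbutan-1-ol; 2 2-(triphenylphosphoranylidene)propanal
Product: 4 (2E,4S)-2,4-dimethylhex-2-enal, via (S)-2-methylbutanal 3 (not isolated)
Conditions: 2,2,6,6-tetramethylpiperidin-1-oxyl (1 mol %), KBr (10 mol %), NaOCl, NaHCO3, CH2Cl2/H2O, 0 °C; dried organic phase, then 2, toluene, 80 °C (sealed vessel)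
Reagents that add atoms: 2-(triphenylphosphoranylidene)propanal (compound 2), CC(C=O)=P(c1ccccc1)(c1ccccc1)c1ccccc1
Why: The nitroxyl/hypochlorite oxidation should give the α-branched aldehyde without epimerization, and the stabilized formyl ylide should give the E-enal in a Wittig reaction; the stereocenter is carried over unchanged from 1.

Step 2
Reactants: 4 (2E,4S)-2,4-dimethylhex-2-enal; 5 2-(diethoxyphosphoryl)acetic acid
Product: 6 (2E,4E,6S)-4,6-dimethylocta-2,4-dienoic acid
Conditions: Zn(OSO2CF3)2, TMEDA, DBU, THF, 23 °C; aq. HCl work-up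
Reagents that add atoms: 2-(diethoxyphosphoryl)acetic acid (compound 5), CCOP(=O)(CC(=O)O)OCC
Why: A Horner–Wadsworth–Emmons reaction of the zinc-bound phosphonoacetate with the enal should give the E,E-dienoic acid directly, under conditions too mild to enolize the γ-stereocenter.

Step 3
Reactants: 7 2,2,6-trimethyl-4H-1,3-dioxin-4-one; 8 ethanethiol
Product: 10 S-ethyl 3-oxobutanethioate, via acetylketene 9 (not isolated)
Conditions: toluene, 110 °C, sealed vessel
Reagents that add atoms: ethanethiol (compound 8), CCS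
Why: Thermal cycloreversion of the dioxinone releases acetone and acetylketene, which the thiol traps as the β-keto thioester (acylketene trapping).

Step 4
Reactants: 10 S-ethyl 3-oxobutanethioate; 11 N,N-dimethylformamide dimethyl acetal
Product: 12 S-ethyl 2-[(dimethylamino)methylidene]-3-oxobutanethioate
Conditions: toluene, 23 °C
Reagents that add atoms: N,N-dimethylformamide dimethyl acetal (compound 11), COC(OC)N(C)C
Why: The doubly activated methylene condenses with the amide acetal (aminomethylenation) to give the enaminone, with methanol as the only by-product.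

Step 5
Reactants: 6 (2E,4E,6S)-4,6-dimethylocta-2,4-dienoic acid; 12 S-ethyl 2-[(dimethylamino)methylidene]-3-oxobutanethioate
Product: 15 S-ethyl 6-[(1E,3E,5S)-3,5-dimethylhepta-1,3-dien-1-yl]-4-oxo-4H-pyran-3-carbothioate, via (2E,4E,6S)-4,6-dimethylocta-2,4-dienoyl chloride 13 (not isolated), via the C-acylated enaminone 14 (not isolated)
Conditions: 6, (COCl)2, N,N-dimethylformamide (cat.), CH2Cl2, 0 → 23 °C, volatiles removed; 12 (2 equiv), LiN(SiMe3)2, THF, −78 °C, then 13; then 3 M HCl, 23 °C
Reagents that add atoms: none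
Why: C-acylation of the lithiated enaminone at its acetyl methyl group (enaminone-anion acylation) gives a 1,3-diketone whose enol oxygen displaces dimethylamine on acidification (addition–elimination), closing the 4-pyranone with the thioester at C3 and the dienyl chain at C6.

Step 6
Reactants: 15 S-ethyl 6-[(1E,3E,5S)-3,5-dimethylhepta-1,3-dien-1-yl]-4-oxo-4H-pyran-3-carbothioate
Product: 16 S-ethyl 6-[(1E,3E,5S)-3,5-dimethylhepta-1,3-dien-1-yl]-4-sulfanylidene-4H-pyran-3-carbothioate
Conditions: Lawesson's reagent (0.55 equiv), toluene, 80 °C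
Reagents that add atoms: Lawesson's reagent, COc1ccc(cc1)P1(=S)SP(=S)(S1)c1ccc(OC)cc1
Why: Lawesson thionation should attack the electron-rich vinylogous-ester carbonyl of the 4-pyranone much faster than the thioester carbonyl.

Step 7
Reactants: 17 3,3-dimethoxybutan-2-one
Product: 19 1-bromo-3,3-dimethoxybutan-2-one, via silyl enol ether 18 (not isolated)
Conditions: LiN(SiMe3)2, Me3SiCl, THF, −78 °C; then N-bromosuccinimide, NaHCO3, THF, 0 °C
Reagents that add atoms: N-bromosuccinimide, O=C1CCC(=O)N1Br
Why: The ketone can enolize only toward its methyl group, so kinetic silyl enol ether formation followed by bromination should place bromine at C1 without disturbing the ketal.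

Step 8
Reactants: 16 S-ethyl 6-[(1E,3E,5S)-3,5-dimethylhepta-1,3-dien-1-yl]-4-sulfanylidene-4H-pyran-3-carbothioate; 19 1-bromo-3,3-dimethoxybutan-2-one
Product: 21 S-ethyl 4-(3,3-dimethoxy-2-oxobutylidene)-6-[(1E,3E,5S)-3,5-dimethylhepta-1,3-dien-1-yl]-4H-pyran-3-carbothioate, via the 4-alkylsulfanylpyrylium bromide 20 (not isolated)
Conditions: CH2Cl2, 23 °C; then PPh3, Et3N, MeCN, 23 → 50 °C
Reagents that add atoms: none
Why: This is an Eschenmoser sulfide contraction: S-alkylation gives a 4-alkylsulfanylpyrylium salt, deprotonation next to sulfur closes an episulfide at the cationic C4, and PPh3 removes sulfur to leave the exocyclic C4a=C5 bond.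

Step 9
Reactants: 21 S-ethyl 4-(3,3-dimethoxy-2-oxobutylidene)-6-[(1E,3E,5S)-3,5-dimethylhepta-1,3-dien-1-yl]-4H-pyran-3-carbothioate
Product: 23 6-[(1E,3E,5S)-3,5-dimethylhepta-1,3-dien-1-yl]-4-(2,3-dioxobutylidene)-4H-pyran-3-carbaldehyde, via the aldehyde ketal 22 (not isolated)
Conditions: Et3SiH, palladium on carbon (10 wt % Pd), acetone, 23 °C; filtration; then CF3CO2H, H2O, CH2Cl2, 0 °C
Reagents that add atoms: water, O
Why: In the Fukuyama reduction, zerovalent palladium inserts into the C–S bond and the silane delivers hydride, so only the thioester should be converted to the aldehyde while the ketal masks the dione; aqueous acid then hydrolyses the ketal to the 1,2-diketone.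

Step 10
Reactants: 23 6-[(1E,3E,5S)-3,5-dimethylhepta-1,3-dien-1-yl]-4-(2,3-dioxobutylidene)-4H-pyran-3-carbaldehyde
Product: 24 (7S)-3-[(1E,3E,5S)-3,5-dimethylhepta-1,3-dien-1-yl]-7-hydroxy-7-methyl-6H-isochromene-6,8(7H)-dione
Conditions: (5aS,10bR)-2-(pentafluorophenyl)-5a,10b-dihydro-4H,6H-indeno[2,1-b][1,2,4]triazolo[4,3-d][1,4]oxazin-2-ium tetrafluoroborate (15 mol %), KN(SiMe3)2 (13 mol %), toluene, 23 °C
Reagents that add atoms: none
Why: The triazolylidene adds to the C8 aldehyde and proton transfer gives the Breslow intermediate, whose nucleophilic C8 attacks the C7 ketone of the 1,2-dione; collapse releases the carbene and the α-ketol. The closest known reaction type is the enantioselective intramolecular crossed aldehyde–ketone benzoin reaction catalysed by aminoindanol-derived triazolium salts. The six-membered carbocycle (C8–C8a–C4a–C5–C6–C7) closes in 6-exo-trig mode from the isomer of the labile C4a=C5 bond that has C6 on the side of C8a, which equilibration should supply. The new stereocenter C7 is under catalyst control: the indane wall shields one face of the Breslow intermediate and a hydrogen bond from its enol OH to the ketone oxygen orders the transition state, so that C8 should add to the Re face of C7 (priority O > C6 > CH3); the sense is to be confirmed in a first run and the mirror-image catalyst used if it is opposite. The step needs C7 over C6 selectivity and acyl-anion over homoenolate reactivity: C6 is deactivated as a doubly vinylogous ester carbonyl while C7 is activated by its neighbouring carbonyl (a five-membered adduct could also revert by retro-benzoin), and the electron-poor N-pentafluorophenyl triazolium with substoichiometric base favours acyl-anion behaviour.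

Step 11
Reactants: 24 (7S)-3-[(1E,3E,5S)-3,5-dimethylhepta-1,3-dien-1-yl]-7-hydroxy-7-methyl-6H-isochromene-6,8(7H)-dione
Product: 25 (7S)-3-[(1E,3E,5S)-3,5-dimethylhepta-1,3-dien-1-yl]-7-methyl-6,8-dioxo-7,8-dihydro-6H-isochromen-7-yl acetate
Conditions: Ac2O, 4-(dimethylamino)pyridine (cat.), pyridine, CH2Cl2, 0 → 23 °C
Reagents that add atoms: acetic anhydride, CC(=O)OC(C)=O
Why: Nucleophile-catalysed acylation of the tertiary alcohol should proceed as for other 7-hydroxy azaphilones; no bond at C7 is broken, so its configuration is kept.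

Step 12
Reactants: 25 (7S)-3-[(1E,3E,5S)-3,5-dimethylhepta-1,3-dien-1-yl]-7-methyl-6,8-dioxo-7,8-dihydro-6H-isochromen-7-yl acetate
Product: 26 sclerotiorin, (7R)-5-chloro-3-[(1E,3E,5S)-3,5-dimethylhepta-1,3-dien-1-yl]-7-methyl-6,8-dioxo-7,8-dihydro-6H-isochromen-7-yl acetate
Conditions: N-chlorosuccinimide, MeCN, 23 °C
Reagents that add atoms: N-chlorosuccinimide, O=C1CCC(=O)N1Cl
Why: Electrophilic chlorination should occur at C5, the α-carbon of the cross-conjugated vinylogous ester O2–C3=C4–C4a=C5–C6=O and the usual halogenation site of the azaphilone core; the C7 descriptor changes from S to R only because chlorine changes the CIP priorities.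

**Compound list**

1 | (S)-2-methylbutan-1-ol | CC[C@H](C)CO | starting material
2 | 2-(triphenylphosphoranylidene)propanal | CC(C=O)=P(c1ccccc1)(c1ccccc1)c1ccccc1 | starting material
3 | (S)-2-methylbutanal | CC[C@H](C)C=O | intermediate
4 | (2E,4S)-2,4-dimethylhex-2-enal | CC[C@H](C)/C=C(C)/C=O | intermediate
5 | 2-(diethoxyphosphoryl)acetic acid | CCOP(=O)(CC(=O)O)OCC | starting material
6 | (2E,4E,6S)-4,6-dimethylocta-2,4-dienoic acid | CC[C@H](C)/C=C(C)/C=C/C(=O)O | intermediate
7 | 2,2,6-trimethyl-4H-1,3-dioxin-4-one | CC1=CC(=O)OC(C)(C)O1 | starting material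
8 | ethanethiol | CCS | starting material
9 | acetylketene (3-oxobut-1-en-1-one) | CC(=O)C=C=O | intermediate
10 | S-ethyl 3-oxobutanethioate | CCSC(=O)CC(C)=O | intermediate
11 | N,N-dimethylformamide dimethyl acetal | COC(OC)N(C)C | starting material
12 | S-ethyl 2-[(dimethylamino)methylidene]-3-oxobutanethioate | CCSC(=O)C(=CN(C)C)C(C)=O | intermediate
13 | (2E,4E,6S)-4,6-dimethylocta-2,4-dienoyl chloride | CC[C@H](C)/C=C(C)/C=C/C(Cl)=O | intermediate
14 | S-ethyl (6E,8E,10S)-2-[(dimethylamino)methylidene]-8,10-dimethyl-3,5-dioxododeca-6,8-dienethioate | CC[C@H](C)/C=C(C)/C=C/C(=O)CC(=O)C(=CN(C)C)C(=O)SCC | intermediate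
15 | S-ethyl 6-[(1E,3E,5S)-3,5-dimethylhepta-1,3-dien-1-yl]-4-oxo-4H-pyran-3-carbothioate | CC[C@H](C)/C=C(C)/C=C/C1=CC(=O)C(C(=O)SCC)=CO1 | intermediate
16 | S-ethyl 6-[(1E,3E,5S)-3,5-dimethylhepta-1,3-dien-1-yl]-4-sulfanylidene-4H-pyran-3-carbothioate | CC[C@H](C)/C=C(C)/C=C/C1=CC(=S)C(C(=O)SCC)=CO1 | intermediate
17 | 3,3-dimethoxybutan-2-one | CC(=O)C(C)(OC)OC | starting material
18 | [(3,3-dimethoxybut-1-en-2-yl)oxy]trimethylsilane | C=C(O[Si](C)(C)C)C(C)(OC)OC | intermediate
19 | 1-bromo-3,3-dimethoxybutan-2-one | COC(C)(OC)C(=O)CBr | intermediate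
20 | 4-[(3,3-dimethoxy-2-oxobutyl)sulfanyl]-2-[(1E,3E,5S)-3,5-dimethylhepta-1,3-dien-1-yl]-5-[(ethylsulfanyl)carbonyl]pyrylium bromide | CC[C@H](C)/C=C(C)/C=C/c1cc(SCC(=O)C(C)(OC)OC)c(C(=O)SCC)c[o+]1.[Br-] | intermediate
21 | S-ethyl 4-(3,3-dimethoxy-2-oxobutylidene)-6-[(1E,3E,5S)-3,5-dimethylhepta-1,3-dien-1-yl]-4H-pyran-3-carbothioate | CC[C@H](C)/C=C(C)/C=C/C1=CC(=CC(=O)C(C)(OC)OC)C(C(=O)SCC)=CO1 | intermediate
22 | 4-(3,3-dimethoxy-2-oxobutylidene)-6-[(1E,3E,5S)-3,5-dimethylhepta-1,3-dien-1-yl]-4H-pyran-3-carbaldehyde | CC[C@H](C)/C=C(C)/C=C/C1=CC(=CC(=O)C(C)(OC)OC)C(C=O)=CO1 | intermediate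
23 | 6-[(1E,3E,5S)-3,5-dimethylhepta-1,3-dien-1-yl]-4-(2,3-dioxobutylidene)-4H-pyran-3-carbaldehyde | CC[C@H](C)/C=C(C)/C=C/C1=CC(=CC(=O)C(C)=O)C(C=O)=CO1 | intermediate
24 | (7S)-3-[(1E,3E,5S)-3,5-dimethylhepta-1,3-dien-1-yl]-7-hydroxy-7-methyl-6H-isochromene-6,8(7H)-dione | CC[C@H](C)/C=C(C)/C=C/C1=CC2=CC(=O)[C@](C)(O)C(=O)C2=CO1 | intermediate
25 | (7S)-3-[(1E,3E,5S)-3,5-dimethylhepta-1,3-dien-1-yl]-7-methyl-6,8-dioxo-7,8-dihydro-6H-isochromen-7-yl acetate | CC[C@H](C)/C=C(C)/C=C/C1=CC2=CC(=O)[C@](C)(OC(C)=O)C(=O)C2=CO1 | intermediate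
26 | sclerotiorin, (7R)-5-chloro-3-[(1E,3E,5S)-3,5-dimethylhepta-1,3-dien-1-yl]-7-methyl-6,8-dioxo-7,8-dihydro-6H-isochromen-7-yl acetate | CC[C@H](C)/C=C(C)/C=C/C1=CC2=C(Cl)C(=O)[C@](C)(OC(C)=O)C(=O)C2=CO1 | target

**Step count and risks**

Total step count: 12. Longest linear sequence: 9 steps (1, 2, 5, 6, 8, 9, 10, 11, 12).

Steps most likely to fail:

Step 10. The carbene may add slowly or unproductively to the vinylogous-formate aldehyde, the carbene or base may attack C1 and open the pyran ring, homoenolate-type reaction may compete, or the ring may close with poor facial selectivity. The fallback sets out from 23 and comes back at 24, replacing umpolung catalysis by a reductive ring closure. SmI2 (THF, −78 °C) reduces the 1,2-dione to its samarium enediolate, which adds through C7 to the aldehyde and forms the same C7–C8 bond. This gives 3-[(1E,3E,5S)-3,5-dimethylhepta-1,3-dien-1-yl]-7,8-dihydroxy-7-methyl-7,8-dihydro-6H-isochromen-6-one F1 as a diastereomer mixture. MnO2 (CH2Cl2, 23 °C) then oxidizes the allylic C8 carbinol to give 24 together with its C7 epimer, (7R)-3-[(1E,3E,5S)-3,5-dimethylhepta-1,3-dien-1-yl]-7-hydroxy-7-methyl-6H-isochromene-6,8(7H)-dione F2. The two are diastereomers because of the fixed side-chain centre and would be separated by preparative HPLC before step 11.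

Step 8. The carbanion next to sulfur may attack the neighbouring thioester carbonyl (thiophene annulation) instead of C4, or the episulfide may fail to lose sulfur. The fallback sets out from 16 and comes back at 21, using intermolecular addition–elimination at a 4-(methylsulfanyl)pyrylium salt. MeOSO2CF3 (CH2Cl2, 0 °C) methylates the thione to 2-[(1E,3E,5S)-3,5-dimethylhepta-1,3-dien-1-yl]-5-[(ethylsulfanyl)carbonyl]-4-(methylsulfanyl)pyrylium trifluoromethanesulfonate F3. Silyl enol ether 18, prepared as in step 7 and distilled, then adds at C4, and methanethiol is lost on warming with 2,6-lutidine in MeCN. This should give 21 without any carbanion on a sulfur-bound side chain.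

Step 9. Palladium hydride may saturate or isomerize the diene and the ylidene bond, the acylpalladium intermediate may lose CO, or sulfur residues from step 8 may poison the catalyst. The fallback sets out from 21 and comes back at 22, which is then hydrolysed to 23 by the acid treatment of step 9; it replaces the palladium reduction by hydride reduction and reoxidation. NaBH4 (EtOH/THF, 0 °C) should reduce the thioester but leave the hindered push–pull ketone, giving {6-[(1E,3E,5S)-3,5-dimethylhepta-1,3-dien-1-yl]-4-(3,3-dimethoxy-2-oxobutylidene)-4H-pyran-3-yl}methanol F4 with loss of ethanethiol. MnO2 (CH2Cl2, 23 °C) then oxidizes this allylic alcohol to aldehyde 22, which is isolated in this variant.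

**Further compounds**

F1 | step 10 | 3-[(1E,3E,5S)-3,5-dimethylhepta-1,3-dien-1-yl]-7,8-dihydroxy-7-methyl-7,8-dihydro-6H-isochromen-6-one (C7/C8 diastereomer mixture) | CC[C@H](C)/C=C(C)/C=C/C1=CC2=CC(=O)C(C)(O)C(O)C2=CO1
F2 | step 10 | (7R)-3-[(1E,3E,5S)-3,5-dimethylhepta-1,3-dien-1-yl]-7-hydroxy-7-methyl-6H-isochromene-6,8(7H)-dione | CC[C@H](C)/C=C(C)/C=C/C1=CC2=CC(=O)[C@@](C)(O)C(=O)C2=CO1
F3 | step 8 | 2-[(1E,3E,5S)-3,5-dimethylhepta-1,3-dien-1-yl]-5-[(ethylsulfanyl)carbonyl]-4-(methylsulfanyl)pyrylium trifluoromethanesulfonate | CC[C@H](C)/C=C(C)/C=C/c1cc(SC)c(C(=O)SCC)c[o+]1.[O-]S(=O)(=O)C(F)(F)F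
F4 | step 9 | {6-[(1E,3E,5S)-3,5-dimethylhepta-1,3-dien-1-yl]-4-(3,3-dimethoxy-2-oxobutylidene)-4H-pyran-3-yl}methanol | CC[C@H](C)/C=C(C)/C=C/C1=CC(=CC(=O)C(C)(OC)OC)C(CO)=CO1
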